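The target is cut back to podocarpic acid, which already holds rings A and B with C4, C5, C10, C19 and sixteen carbons. The unactivated C2 oxygen is traced to a C2–H bond that lies 1,3-diaxial to the axial C19 carbon on C4 of ring A. In one operation the C19 amidyl radical removes the 2β hydrogen and the C2–O bond closes a 2β,19-γ-lactone, setting C2 and masking C19. The precursor is the 7-oxo-12-methoxy C19 primary amide; its ring B ketone shields the competing C6–H bonds. Ring C is then cut down to C11, C12 and C17, and the Z side chain comes from but-2-yn-1-ol.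

Key step: step 4

Remark on the chemistry: podocarpane numbering is used up to compound 14 and labdane numbering from 15 on (podocarpane C14 becomes labdane C17). The C7 carbonyl cannot pass the dissolving-metal step, so it is removed after the key step and the 7α-hydroxyl is returned later by allylic oxidation. Natural (+)-podocarpic acid and but-2-yn-1-ol are taken as commercial.

Step 1
Reactants: 1 podocarpic acid (12-hydroxypodocarpa-8,11,13-trien-19-oic acid; axial 4β-CO2H, 5α-H, 10β-CH3)
Product: 2 O-methylpodocarpic acid (12-methoxypodocarpa-8,11,13-trien-19-oic acid)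
Conditions: Me2SO4, aq. NaOH, 0 °C → rt; then aq. HCl
Reagents that add atoms: dimethyl sulfate, COS(=O)(=O)OC
Why: Williamson ether synthesis in which the phenoxide should be methylated much faster than the hindered axial carboxylate on quaternary C4, so the acid stays free for step 2.

Step 2
Reactants: 2 O-methylpodocarpic acid
Product: 4 O-methylpodocarpamide (12-methoxypodocarpa-8,11,13-trien-19-amide), via acid chloride 3 (not isolated)
Conditions: (COCl)2, cat. DMF, CH2Cl2, 0 °C → rt; evaporate; NH3, THF, 0 °C
Reagents that add atoms: ammonia, N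
Why: Nucleophilic acyl substitution through the acid chloride, which is needed because the axial neopentyl-type carboxyl group is too hindered for direct amidation.

Step 3
Reactants: 4 O-methylpodocarpamide
Product: 5 12-methoxy-7-oxopodocarpa-8,11,13-trien-19-amide
Conditions: CrO3, AcOH–H2O, rt
Reagents that add atoms: chromium trioxide, O=[Cr](=O)=O
Why: Chromium(VI) benzylic oxidation at C7, the only benzylic CH2 and one activated by the para methoxy group, while the primary amide and the aryl ether should be inert.

Step 4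
Reactants: 5 12-methoxy-7-oxopodocarpa-8,11,13-trien-19-amide
Product: 9 12-methoxy-7-oxopodocarpa-8,11,13-trien-19,2β-olide, via N-iodoamide 6 (not isolated), via 2α-iodo amide 7 (not isolated), via iminolactone 8 (not isolated)
Conditions: Pb(OAc)4, I2, PhCl, visible light (tungsten lamp), 25–40 °C; then THF–H2O–AcOH, rt
Reagents that add atoms: water, O
Why: Lead tetraacetate and iodine should convert the amide into N-iodoamide 6, whose N–I bond is cleaved by visible light (which the aryl ketone does not absorb) to an amidyl radical that takes the axial 2β hydrogen through a six-membered transition state (1,5-hydrogen transfer). The C2 radical should collect iodine on the open α face to give 7, and the carbonyl oxygen of the axial amide then displaces the equatorial iodide from the β face to iminolactone 8, which aqueous acid hydrolyses to lactone 9. The closest known reaction type is the photolysis of N-iodoamides to γ-lactones, a Hofmann–Löffler–Freytag-type remote functionalisation. The one ring formed, the five-membered lactone, closes in the 5-exo-tet mode by O-alkylation at C2. The new stereocentre C2 is controlled by the tether, because oxygen can reach C2 only on the β face on which C19 stands. The step needs abstraction at C2 and not at C6 or C20: the C7 ketone makes the C6 hydrogens electron-poor and mismatched for the electrophilic amidyl radical, and C20 would need a 1,6-transfer from a stronger primary C–H bond.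

Step 5
Reactants: 9 12-methoxy-7-oxopodocarpa-8,11,13-trien-19,2β-olide
Product: 10 12-methoxypodocarpa-8,11,13-trien-19,2β-olide
Conditions: H2 (3 atm), 10% Pd/C, AcOH, cat. HClO4, rt
Reagents that add atoms: none
Why: Catalytic hydrogenolysis of a para-methoxyaryl ketone to the methylene group through the benzylic alcohol, which removes a carbonyl that has done its work at C6 and would not survive step 7, while lactone and anisole should be untouched.

Step 6
Reactants: 10 12-methoxypodocarpa-8,11,13-trien-19,2β-olide
Product: 11 12-methoxypodocarpa-8,11,13-triene-2β,19-diol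
Conditions: LiAlH4, THF, 0 °C → reflux; aq. NaOH work-up
Reagents that add atoms: none
Why: Hydride reduction of the lactone to the diol, in which no stereocentre is touched, so the axial 2β-hydroxyl and the axial C19 CH2OH are kept.

Step 7
Reactants: 11 12-methoxypodocarpa-8,11,13-triene-2β,19-diol
Product: 12 12-methoxypodocarpa-8,12-diene-2β,19-diol
Conditions: Li, NH3(l), THF, t-BuOH, −78 → −33 °C; solid NH4Cl
Reagents that add atoms: none
Why: Birch reduction in which the anisole ring should be protonated at C11 and C14, leaving the enol ether C12=C13 and the tetrasubstituted C8=C9 bond, with both hydroxyl groups protected as alkoxides.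

Step 8
Reactants: 12 12-methoxypodocarpa-8,12-diene-2β,19-diol
Product: 13 methyl 2β,19-dihydroxy-13-oxo-12,13-secopodocarp-8-en-12-oate
Conditions: O3 (1 equiv, Sudan Red 7B end-point), CH2Cl2–MeOH, pyridine, −78 °C; Me2S
Reagents that add atoms: ozone, [O-][O+]=O
Why: Chemoselective ozonolysis in which the electron-rich, unhindered enol ether should react before the hindered ring-fusion C8=C9 bond, giving the methyl ester at C12 and the aldehyde at C13.

Step 9
Reactants: 13 methyl 2β,19-dihydroxy-13-oxo-12,13-secopodocarp-8-en-12-oate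
Product: 15 methyl 2β,19-dihydroxy-17-oxo-13,14,15,16-tetranorlabd-8-en-12-oate, via piperidine dienamine 14 (not isolated)
Conditions: piperidine, MgSO4, CH2Cl2, rt; filter, evaporate; O3, CH2Cl2, −78 °C; Me2S
Reagents that add atoms: ozone, [O-][O+]=O
Why: One-carbon degradation of an aldehyde by enamine ozonolysis, in which the terminal, most electron-rich C13=C14 bond of the dienamine should be cleaved first, so that C13 leaves as a formamide and C14 stays as a formyl group conjugated with C8=C9.

Step 10
Reactants: 15 methyl 2β,19-dihydroxy-17-oxo-13,14,15,16-tetranorlabd-8-en-12-oate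
Product: 18 methyl 2β,19-dihydroxy-13,14,15,16-tetranorlabd-8(17)-en-12-oate (9α-H), via tosylhydrazone 16 (not isolated), via allylic diazene 17 (not isolated)
Conditions: TsNHNH2, THF, rt; evaporate; catecholborane (excess), CHCl3, 0 °C; NaOAc·3H2O, 65 °C
Reagents that add atoms: none
Why: Reductive 1,3-transposition of an α,β-unsaturated tosylhydrazone, in which 1,2-hydride addition and loss of sulfinate give the allylic diazene, whose retro-ene loss of N2 moves the double bond to C8=C17 and should deliver hydrogen to C9 on the α face, opposite the axial C20 methyl group, which sets the 9α-H with the side chain equatorial.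

Step 11
Reactants: 18 methyl 2β,19-dihydroxy-13,14,15,16-tetranorlabd-8(17)-en-12-oate
Product: 19 2β,19-dihydroxy-13,14,15,16-tetranorlabd-8(17)-en-12-oic acid
Conditions: LiOH, THF–MeOH–H2O, rt; then 1 M HCl to pH 3
Reagents that add atoms: lithium hydroxide, [Li+].[OH-]
Why: Saponification of the unhindered methyl ester, placed before any acetate is present so that C12 can later be reduced as the free acid.

Step 12
Reactants: 19 2β,19-dihydroxy-13,14,15,16-tetranorlabd-8(17)-en-12-oic acid
Product: 20 19-acetoxy-2β-hydroxy-13,14,15,16-tetranorlabd-8(17)-en-12-oic acid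
Conditions: Ac2O (2.2 equiv), pyridine, 0 °C; then H2O, rt
Reagents that add atoms: acetic anhydride, CC(=O)OC(C)=O
Why: Selective O-acylation of the primary C19 hydroxyl, since the axial 2β-hydroxyl is flanked by the syn-axial C19 and C20 groups and should stay free, and the mixed anhydride formed at the carboxyl group is hydrolysed on aqueous work-up.

Step 13
Reactants: 20 19-acetoxy-2β-hydroxy-13,14,15,16-tetranorlabd-8(17)-en-12-oic acid
Product: 22 19-acetoxy-13,14,15,16-tetranorlabd-8(17)-ene-2β,12-diol, via isobutyl mixed anhydride 21 (not isolated)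
Conditions: i-BuOCOCl, N-methylmorpholine, THF, −15 °C; NaBH4, H2O, 0 °C
Reagents that add atoms: none
Why: Chemoselective reduction of a carboxylic acid through its mixed carbonic anhydride with NaBH4, which should spare the acetate and the exocyclic alkene.

Step 14
Reactants: 22 19-acetoxy-13,14,15,16-tetranorlabd-8(17)-ene-2β,12-diol
Product: 23 19-acetoxy-12-iodo-13,14,15,16-tetranorlabd-8(17)-en-2β-ol
Conditions: PPh3, I2, imidazole, CH2Cl2, 0 °C
Reagents that add atoms: iodine, II
Why: Appel-type iodination in which the unhindered primary alcohol is activated and displaced by iodide (SN2), while the hindered axial secondary alcohol should not react.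

Step 15
Reactants: 23 19-acetoxy-12-iodo-13,14,15,16-tetranorlabd-8(17)-en-2β-ol
Product: 24 19-acetoxy-12-iodo-13,14,15,16-tetranorlabd-8(17)-en-2-one
Conditions: Dess–Martin periodinane, CH2Cl2, rt
Reagents that add atoms: none
Why: Dess–Martin oxidation of the secondary alcohol to the C2 ketone, which removes the C2 stereocentre and should leave iodide, acetate and alkene alone.

Step 16
Reactants: 24 19-acetoxy-12-iodo-13,14,15,16-tetranorlabd-8(17)-en-2-one
Product: 25 19-acetoxy-7α-hydroxy-12-iodo-13,14,15,16-tetranorlabd-8(17)-en-2-one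
Conditions: SeO2 (0.5 equiv), t-BuOOH, CH2Cl2, rt
Reagents that add atoms: selenium dioxide, O=[Se]=O; tert-butyl hydroperoxide, CC(C)(C)OO
Why: Selenium dioxide allylic oxidation (ene reaction, then [2,3]-sigmatropic shift) at the C7 methylene of the 1,1-disubstituted alkene, with oxygen delivered axially on the α face to give the 7α-alcohol, as expected for 8(17)-ene decalins, and placed before the trisubstituted side-chain alkene exists.

Step 17
Reactants: 25 19-acetoxy-7α-hydroxy-12-iodo-13,14,15,16-tetranorlabd-8(17)-en-2-one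
Product: 26 19-acetoxy-12-iodo-7α-(triethylsilyloxy)-13,14,15,16-tetranorlabd-8(17)-en-2-one
Conditions: TESCl, imidazole, DMF, 0 °C → rt
Reagents that add atoms: chlorotriethylsilane, CC[Si](Cl)(CC)CC
Why: Silyl ether formation, which masks the only acidic hydrogen before the organozinc reagent is made.

Step 18
Reactants: 27 but-2-yn-1-ol
Product: 29 (Z)-3-iodobut-2-en-1-ol, via cyclic alkenylalanate 28 (not isolated)
Conditions: Red-Al, THF, 0 °C → rt; I2, −78 → 0 °C
Reagents that add atoms: iodine, II
Why: Hydroxyl-directed trans-hydroalumination of the propargylic alcohol should place aluminium on C3 in a five-membered alanate, and iodinolysis with retention then gives the Z iodide with iodine cis to CH2OH.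

Step 19
Reactants: 29 (Z)-3-iodobut-2-en-1-ol
Product: 30 (Z)-tert-butyl[(3-iodobut-2-en-1-yl)oxy]dimethylsilane
Conditions: TBSCl, imidazole, CH2Cl2, rt
Reagents that add atoms: tert-butyldimethylsilyl chloride, CC(C)(C)[Si](C)(C)Cl
Why: Silylation of the primary alcohol so that it cannot protonate the organozinc partner in step 20.

Step 20
Reactants: 26 19-acetoxy-12-iodo-7α-(triethylsilyloxy)-13,14,15,16-tetranorlabd-8(17)-en-2-one; 30 (Z)-tert-butyl[(3-iodobut-2-en-1-yl)oxy]dimethylsilane
Product: 32 19-acetoxy-15-(tert-butyldimethylsilyloxy)-7α-(triethylsilyloxy)labda-8(17),13Z-dien-2-one, via alkylzinc iodide 31 (not isolated)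
Conditions: Zn dust (activated with 1,2-dibromoethane and TMSCl), LiCl, THF–DMA, 40 °C; then 30, PdCl2(dppf) (5 mol%), rt → 45 °C
Reagents that add atoms: none
Why: Negishi sp3–sp2 cross-coupling in which zinc insertion into the primary iodide gives a reagent that tolerates ketone and ester, and palladium should join it to the vinyl iodide with retention of the Z geometry, forming the C12–C13 bond.

Step 21
Reactants: 32 19-acetoxy-15-(tert-butyldimethylsilyloxy)-7α-(triethylsilyloxy)labda-8(17),13Z-dien-2-one
Product: 33 19-acetoxy-7α,15-dihydroxylabda-8(17),13Z-dien-2-one (target)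
Conditions: HF·pyridine, pyridine, THF, 0 °C → rt
Reagents that add atoms: none
Why: Fluoride-mediated cleavage of both silyl ethers, under which the acetate, the ketone and the two allylic alcohols should be stable.

Compound list
1 | podocarpic acid (12-hydroxypodocarpa-8,11,13-trien-19-oic acid) | C1C[C@H]2[C@@](C)(C(O)=O)CCC[C@]2(C)c3cc(O)ccc13 | starting material
2 | O-methylpodocarpic acid | C1C[C@H]2[C@@](C)(C(O)=O)CCC[C@]2(C)c3cc(OC)ccc13 | intermediate
3 | O-methylpodocarpoyl chloride | C1C[C@H]2[C@@](C)(C(Cl)=O)CCC[C@]2(C)c3cc(OC)ccc13 | intermediate (not isolated)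
4 | O-methylpodocarpamide (12-methoxypodocarpa-8,11,13-trien-19-amide) | C1C[C@H]2[C@@](C)(C(N)=O)CCC[C@]2(C)c3cc(OC)ccc13 | intermediate
5 | 12-methoxy-7-oxopodocarpa-8,11,13-trien-19-amide | O=C1C[C@H]2[C@@](C)(C(N)=O)CCC[C@]2(C)c3cc(OC)ccc13 | intermediate
6 | N-iodo-12-methoxy-7-oxopodocarpa-8,11,13-trien-19-amide | O=C1C[C@H]2[C@@](C)(C(NI)=O)CCC[C@]2(C)c3cc(OC)ccc13 | intermediate (not isolated)
7 | 2α-iodo-12-methoxy-7-oxopodocarpa-8,11,13-trien-19-amide | O=C1C[C@H]2[C@@](C)(C(N)=O)C[C@H](I)C[C@]2(C)c3cc(OC)ccc13 | intermediate (not isolated)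
8 | 19-imino-12-methoxy-2β,19-epoxypodocarpa-8,11,13-trien-7-one (iminolactone) | O=C1C[C@H]2[C@@](C)(C(=N)O4)C[C@@H]4C[C@]2(C)c3cc(OC)ccc13 | intermediate (not isolated)
9 | 12-methoxy-7-oxopodocarpa-8,11,13-trien-19,2β-olide | O=C1C[C@H]2[C@@](C)(C(=O)O4)C[C@@H]4C[C@]2(C)c3cc(OC)ccc13 | intermediate
10 | 12-methoxypodocarpa-8,11,13-trien-19,2β-olide | C1C[C@H]2[C@@](C)(C(=O)O4)C[C@@H]4C[C@]2(C)c3cc(OC)ccc13 | intermediate
11 | 12-methoxypodocarpa-8,11,13-triene-2β,19-diol | C1C[C@H]2[C@@](C)(CO)C[C@@H](O)C[C@]2(C)c3cc(OC)ccc13 | intermediate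
12 | 12-methoxypodocarpa-8,12-diene-2β,19-diol | C1C[C@H]2[C@@](C)(CO)C[C@@H](O)C[C@]2(C)C3=C1CC=C(OC)C3 | intermediate
13 | methyl 2β,19-dihydroxy-13-oxo-12,13-secopodocarp-8-en-12-oate | C1C[C@H]2[C@@](C)(CO)C[C@@H](O)C[C@]2(C)C(CC(=O)OC)=C1CC=O | intermediate
14 | methyl 2β,19-dihydroxy-13-(piperidin-1-yl)-12,13-secopodocarpa-8,13E-dien-12-oate (dienamine) | C1C[C@H]2[C@@](C)(CO)C[C@@H](O)C[C@]2(C)C(CC(=O)OC)=C1/C=C/N3CCCCC3 | intermediate (not isolated)
15 | methyl 2β,19-dihydroxy-17-oxo-13,14,15,16-tetranorlabd-8-en-12-oate | C1C[C@H]2[C@@](C)(CO)C[C@@H](O)C[C@]2(C)C(CC(=O)OC)=C1C=O | intermediate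
16 | tosylhydrazone of 15 (E at C=N) | C1C[C@H]2[C@@](C)(CO)C[C@@H](O)C[C@]2(C)C(CC(=O)OC)=C1/C=N/NS(=O)(=O)c3ccc(C)cc3 | intermediate (not isolated)
17 | methyl 17-diazenyl-2β,19-dihydroxy-13,14,15,16-tetranorlabd-8-en-12-oate (allylic diazene) | C1C[C@H]2[C@@](C)(CO)C[C@@H](O)C[C@]2(C)C(CC(=O)OC)=C1CN=N | intermediate (not isolated)
18 | methyl 2β,19-dihydroxy-13,14,15,16-tetranorlabd-8(17)-en-12-oate (9α-H) | C=C1CC[C@H]2[C@@](C)(CO)C[C@@H](O)C[C@]2(C)[C@H]1CC(=O)OC | intermediate
19 | 2β,19-dihydroxy-13,14,15,16-tetranorlabd-8(17)-en-12-oic acid | C=C1CC[C@H]2[C@@](C)(CO)C[C@@H](O)C[C@]2(C)[C@H]1CC(=O)O | intermediate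
20 | 19-acetoxy-2β-hydroxy-13,14,15,16-tetranorlabd-8(17)-en-12-oic acid | C=C1CC[C@H]2[C@@](C)(COC(C)=O)C[C@@H](O)C[C@]2(C)[C@H]1CC(=O)O | intermediate
21 | isobutyl carbonic mixed anhydride of 20 | C=C1CC[C@H]2[C@@](C)(COC(C)=O)C[C@@H](O)C[C@]2(C)[C@H]1CC(=O)OC(=O)OCC(C)C | intermediate (not isolated)
22 | 19-acetoxy-13,14,15,16-tetranorlabd-8(17)-ene-2β,12-diol | C=C1CC[C@H]2[C@@](C)(COC(C)=O)C[C@@H](O)C[C@]2(C)[C@H]1CCO | intermediate
23 | 19-acetoxy-12-iodo-13,14,15,16-tetranorlabd-8(17)-en-2β-ol | C=C1CC[C@H]2[C@@](C)(COC(C)=O)C[C@@H](O)C[C@]2(C)[C@H]1CCI | intermediate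
24 | 19-acetoxy-12-iodo-13,14,15,16-tetranorlabd-8(17)-en-2-one | C=C1CC[C@H]2[C@@](C)(COC(C)=O)CC(=O)C[C@]2(C)[C@H]1CCI | intermediate
25 | 19-acetoxy-7α-hydroxy-12-iodo-13,14,15,16-tetranorlabd-8(17)-en-2-one | C=C1[C@H](O)C[C@H]2[C@@](C)(COC(C)=O)CC(=O)C[C@]2(C)[C@H]1CCI | intermediate
26 | 19-acetoxy-12-iodo-7α-(triethylsilyloxy)-13,14,15,16-tetranorlabd-8(17)-en-2-one | C=C1[C@H](O[Si](CC)(CC)CC)C[C@H]2[C@@](C)(COC(C)=O)CC(=O)C[C@]2(C)[C@H]1CCI | intermediate
27 | but-2-yn-1-ol | CC#CCO | starting material
28 | sodium cyclic (Z)-alkenylalanate from 27 and Red-Al | CC1=CCO[Al-]1(OCCOC)OCCOC.[Na+] | intermediate (not isolated)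
29 | (Z)-3-iodobut-2-en-1-ol | C/C(I)=C/CO | intermediate
30 | (Z)-tert-butyl[(3-iodobut-2-en-1-yl)oxy]dimethylsilane | C/C(I)=C/CO[Si](C)(C)C(C)(C)C | intermediate
31 | alkylzinc iodide from 26 (C12–ZnI) | C=C1[C@H](O[Si](CC)(CC)CC)C[C@H]2[C@@](C)(COC(C)=O)CC(=O)C[C@]2(C)[C@H]1CC[Zn]I | intermediate (not isolated)
32 | 19-acetoxy-15-(tert-butyldimethylsilyloxy)-7α-(triethylsilyloxy)labda-8(17),13Z-dien-2-one | C=C1[C@H](O[Si](CC)(CC)CC)C[C@H]2[C@@](C)(COC(C)=O)CC(=O)C[C@]2(C)[C@H]1CC/C(C)=C\CO[Si](C)(C)C(C)(C)C | intermediate
33 | 19-acetoxy-7α,15-dihydroxylabda-8(17),13Z-dien-2-one | C=C1[C@H](O)C[C@H]2[C@@](C)(COC(C)=O)CC(=O)C[C@]2(C)[C@H]1CC/C(C)=C\CO | target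

Total step count: 21. Longest linear sequence: 19 steps (steps 1–17, 20 and 21); steps 18 and 19 make the side-chain iodide.

Steps most likely to fail

1. Step 4. Hydrogen transfer may go to C6 or C20 instead of C2, the C2 iodide may close through nitrogen to a lactam, or the anisole ring may be iodinated (an aryl iodide would be cleaved again under the conditions of step 5). The fallback replaces the tethered radical by an intermolecular, sterically governed C–H chlorination followed by carboxylate displacement, and sets out from 2. CrO3 in acetic acid should give 12-methoxy-7-oxopodocarpa-8,11,13-trien-19-oic acid F1. A hindered N-chloroamide (N-tert-butyl-N-chloro-3,5-bis(trifluoromethyl)benzamide, visible light, PhCF3, 55 °C) should then chlorinate C2, the least hindered and most electron-rich methylene of ring A, from the α face, as it does in related trans-decalin terpenoids, to give 2α-chloro-12-methoxy-7-oxopodocarpa-8,11,13-trien-19-oic acid F2. K2CO3 in DMF at 80 °C should let the axial C19 carboxylate displace the equatorial chloride with inversion, which comes back to the route at lactone 9.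

2. Step 10. Hydrogen delivery to C9 may show poor facial selectivity, or reduction of the hindered hydrazone may stall. The fallback sets C9 under thermodynamic control and brings C17 in by olefination, setting out from 15. Baeyer–Villiger oxidation of the enal (mCPBA, NaHCO3, CH2Cl2, 0 °C) should give methyl 8-formyloxy-2β,19-dihydroxy-13,14,15,16,17-pentanorlabd-8-en-12-oate F3. K2CO3 in methanol should release methyl 2β,19-dihydroxy-8-oxo-13,14,15,16,17-pentanorlabdan-12-oate F4, in which C9 can equilibrate to the equatorial side chain (9α-H). Wittig methylenation (Ph3P=CH2 in excess, THF) should return to the route at 18; in this variant C17 comes from the ylide.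

3. Step 8. Ozone may also cleave the tetrasubstituted C8=C9 bond, or the enol ether may hydrolyse before it is cleaved. The fallback uses a sterically demanding oxidant and a separate cleavage, setting out from 12. Catalytic OsO4 with NMO (acetone–water, pyridine buffer, 0 °C) should dihydroxylate only the enol ether, whose hemiketal collapses to 2β,13,19-trihydroxypodocarp-8-en-12-one F5 (C13 epimers, of no consequence). Pb(OAc)4 in methanol at 0 °C should cleave this α-hydroxy ketone to the C12 methyl ester and the C13 aldehyde, which comes back to the route at 13.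

Further compounds
F1 | step 4 | 12-methoxy-7-oxopodocarpa-8,11,13-trien-19-oic acid | O=C1C[C@H]2[C@@](C)(C(O)=O)CCC[C@]2(C)c3cc(OC)ccc13
F2 | step 4 | 2α-chloro-12-methoxy-7-oxopodocarpa-8,11,13-trien-19-oic acid | O=C1C[C@H]2[C@@](C)(C(O)=O)C[C@H](Cl)C[C@]2(C)c3cc(OC)ccc13
F3 | step 10 | methyl 8-formyloxy-2β,19-dihydroxy-13,14,15,16,17-pentanorlabd-8-en-12-oate | C1C[C@H]2[C@@](C)(CO)C[C@@H](O)C[C@]2(C)C(CC(=O)OC)=C1OC=O
F4 | step 10 | methyl 2β,19-dihydroxy-8-oxo-13,14,15,16,17-pentanorlabdan-12-oate | O=C1CC[C@H]2[C@@](C)(CO)C[C@@H](O)C[C@]2(C)[C@H]1CC(=O)OC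
F5 | step 8 | 2β,13,19-trihydroxypodocarp-8-en-12-one | C1C[C@H]2[C@@](C)(CO)C[C@@H](O)C[C@]2(C)C3=C1CC(O)C(=O)C3
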